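The plan cuts ring B, the trans-fused methylene lactone, at C27–C19 and C2–C1. In one flask a lithiated 2-methallyl-1,3-dithiane (latent C19 carbinol carrying C16–C18) adds to C27 of a 5-substituted butenolide anti to the C6 side chain, and the lactone enolate is aminomethylated at C2 by Eschenmoser's salt. The step exploits C27 of ring B bearing three carbon neighbours (C19, C6, C2) with C19 trans to C7. The precursor is the (5R)-furan-2(5H)-one whose side chain already holds C8 (S), the silylated C9 hydroxyl and C11 as an allyl dioxolane; metathesis of the two terminal olefins later closes the ten-membered ring A.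

Key step: step 14

Remarks and assumptions:
- Atoms are numbered by their position in the target SMILES.
- With carbon at C7, the butenolide stereocentre C6 of 19 is (R) by the CIP rules (C27 outranks C7); a label (S) holds only where C7 bears oxygen. Descriptors at C6 and C27 change along the route for priority reasons only; the SMILES strings are authoritative.
- The C9 hydroxyl is carried as a TBS ether so that it leaves in the same acidic operation as the C11 dioxolane, which removes a fluoride step from the base-sensitive end-game.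
- (R)-1,2-Epoxy-5-hexene, (R)-4-benzyl-2-oxazolidinone and (R)-2-methylbutanoic acid are assumed to be bought as single enantiomers.

Step 1
Reactants: 1 (2R)-2-(but-3-en-1-yl)oxirane
Product: 3 (5R)-5-(but-3-en-1-yl)oxolan-2-one, via hydroxy acid 2 (not isolated)
Conditions: AcOH, LiN(i-Pr)2 (2 equiv), THF/HMPA, 0 → 40 °C; aq. HCl; TsOH (cat.), PhMe, 60 °C
Reagents that add atoms: acetic acid, CC(=O)O
Why: The acetic acid dianion (Creger lactone synthesis) opens the terminal epoxide at its CH2 carbon by SN2, so the carbinol centre C6 is untouched, and acid-promoted lactonisation of the γ-hydroxy acid closes ring B.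

Step 2
Reactants: 3 (5R)-5-(but-3-en-1-yl)oxolan-2-one
Product: 4 3-[(2R)-5-oxooxolan-2-yl]propanoic acid
Conditions: RuCl3·xH2O (cat.), NaIO4, CCl4/MeCN/H2O, 23 °C
Reagents that add atoms: sodium periodate, [Na+].[O-]I(=O)(=O)=O; water, O
Why: Catalytic RuO4 (Sharpless conditions) cleaves the terminal olefin oxidatively to the carboxylic acid and leaves the saturated lactone and C6 untouched.

Step 3
Reactants: 4 3-[(2R)-5-oxooxolan-2-yl]propanoic acid; 5 (4R)-4-benzyl-1,3-oxazolidin-2-one
Product: 7 (4R)-4-benzyl-3-{3-[(2R)-5-oxooxolan-2-yl]propanoyl}-1,3-oxazolidin-2-one, via mixed pivalic anhydride 6 (not isolated)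
Conditions: t-BuCOCl, Et3N, THF, −20 °C; then 5, LiCl, −20 → 23 °C
Reagents that add atoms: none
Why: N-Acylation of the oxazolidinone through the mixed pivalic anhydride (LiCl/Et3N activation) is the standard Evans imide synthesis, and the unactivated lactone does not compete.

Step 4
Reactants: 7 (4R)-4-benzyl-3-{3-[(2R)-5-oxooxolan-2-yl]propanoyl}-1,3-oxazolidin-2-one
Product: 9 (4R)-4-benzyl-3-{(2S)-2-(hydroxymethyl)-3-[(2S)-5-oxooxolan-2-yl]propanoyl}-1,3-oxazolidin-2-one, via titanium enolate 8 (not isolated)
Conditions: TiCl4, i-Pr2NEt, CH2Cl2, 0 °C; then 1,3,5-trioxane, TiCl4, 0 °C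
Reagents that add atoms: 1,3,5-trioxane, C1OCOCO1
Why: Evans hydroxymethylation: soft enolisation touches only the chelating imide, and formaldehyde released from trioxane attacks the Z-enolate on the face opposite the benzyl group of the (R)-auxiliary, which should set C8 as (S).

Step 5
Reactants: 9 (4R)-4-benzyl-3-{(2S)-2-(hydroxymethyl)-3-[(2S)-5-oxooxolan-2-yl]propanoyl}-1,3-oxazolidin-2-one
Product: 10 (4R)-4-benzyl-3-{(2S)-2-{[(tert-butyldimethylsilyl)oxy]methyl}-3-[(2S)-5-oxooxolan-2-yl]propanoyl}-1,3-oxazolidin-2-one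
Conditions: TBSCl, imidazole, CH2Cl2, 23 °C
Reagents that add atoms: tert-butyldimethylsilyl chloride, CC(C)(C)[Si](C)(C)Cl
Why: Standard imidazole-mediated silylation of the primary alcohol under conditions too mild for retro-aldol cleavage or epimerisation at C8.

Step 6
Reactants: 10 (4R)-4-benzyl-3-{(2S)-2-{[(tert-butyldimethylsilyl)oxy]methyl}-3-[(2S)-5-oxooxolan-2-yl]propanoyl}-1,3-oxazolidin-2-one
Product: 11 S-ethyl (2S)-2-{[(tert-butyldimethylsilyl)oxy]methyl}-3-[(2S)-5-oxooxolan-2-yl]propanethioate
Conditions: EtSH, n-BuLi, THF, −78 → 0 °C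
Reagents that add atoms: ethanethiol, CCS
Why: Transthioesterification with lithium ethanethiolate attacks the activated exocyclic imide carbonyl, releases the auxiliary without touching C8 and tolerates the far less electrophilic lactone.

Step 7
Reactants: 11 S-ethyl (2S)-2-{[(tert-butyldimethylsilyl)oxy]methyl}-3-[(2S)-5-oxooxolan-2-yl]propanethioate
Product: 12 (2S)-2-{[(tert-butyldimethylsilyl)oxy]methyl}-3-[(2S)-5-oxooxolan-2-yl]propanal
Conditions: Et3SiH, Pd/C (10 %), acetone, 23 °C
Reagents that add atoms: none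
Why: Fukuyama reduction (palladium insertion into the C–S bond, hydride transfer from the silane) gives the aldehyde under neutral conditions, so the α-stereocentre C8, the lactone and the silyl ether should survive.

Step 8
Reactants: 12 (2S)-2-{[(tert-butyldimethylsilyl)oxy]methyl}-3-[(2S)-5-oxooxolan-2-yl]propanal
Product: 13 (5S)-5-[(2S)-2-{[(tert-butyldimethylsilyl)oxy]methyl}-3-hydroxyhex-5-en-1-yl]oxolan-2-one (C11 carbinol as a mixture)
Conditions: allyl bromide, indium powder, THF/H2O, 23 °C
Reagents that add atoms: allyl bromide, C=CCBr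
Why: Barbier-type allylation with allylindium in aqueous THF is chemoselective for the aldehyde over the lactone; the new carbinol centre C11 forms without control, which is irrelevant because it is oxidised in step 9.

Step 9
Reactants: 13 (5S)-5-[(2S)-2-{[(tert-butyldimethylsilyl)oxy]methyl}-3-hydroxyhex-5-en-1-yl]oxolan-2-one
Product: 14 (5S)-5-[(2S)-2-{[(tert-butyldimethylsilyl)oxy]methyl}-3-oxohex-5-en-1-yl]oxolan-2-one
Conditions: Dess–Martin periodinane, pyridine, CH2Cl2, 0 °C
Reagents that add atoms: none
Why: Dess–Martin oxidation under pyridine buffering should give the β,γ-unsaturated ketone without moving the olefin into conjugation and without epimerising C8.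

Step 10
Reactants: 14 (5S)-5-[(2S)-2-{[(tert-butyldimethylsilyl)oxy]methyl}-3-oxohex-5-en-1-yl]oxolan-2-one
Product: 15 (5S)-5-{(2S)-2-(2-allyl-1,3-dioxolan-2-yl)-3-[(tert-butyldimethylsilyl)oxy]propyl}oxolan-2-one
Conditions: TMSOCH2CH2OTMS, TMSOTf (cat.), CH2Cl2, −78 → −20 °C; pyridine
Reagents that add atoms: 1,2-bis(trimethylsilyloxy)ethane, C[Si](C)(C)OCCO[Si](C)(C)C
Why: Noyori ketalisation (silyl triflate catalysis, aprotic, low temperature) converts the ketone into the dioxolane without olefin migration and without loss of the TBS ether.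

Step 11
Reactants: 15 (5S)-5-{(2S)-2-(2-allyl-1,3-dioxolan-2-yl)-3-[(tert-butyldimethylsilyl)oxy]propyl}oxolan-2-one
Product: 17 (5R)-5-{(2S)-2-(2-allyl-1,3-dioxolan-2-yl)-3-[(tert-butyldimethylsilyl)oxy]propyl}-3-(phenylselanyl)oxolan-2-one (C2 as a mixture; descriptor change at C6 only), via lithium enolate 16 (not isolated)
Conditions: LiN(i-Pr)2, THF, −78 °C; then PhSeBr, −78 °C
Reagents that add atoms: phenylselenyl bromide, Br[Se]c1ccccc1
Why: Kinetic deprotonation gives the lactone enolate (the only acidic site), which is selenenylated at C2; the configuration at C2 is irrelevant.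

Step 12
Reactants: 17 (5R)-5-{(2S)-2-(2-allyl-1,3-dioxolan-2-yl)-3-[(tert-butyldimethylsilyl)oxy]propyl}-3-(phenylselanyl)oxolan-2-one
Product: 19 (5R)-5-{(2S)-2-(2-allyl-1,3-dioxolan-2-yl)-3-[(tert-butyldimethylsilyl)oxy]propyl}furan-2(5H)-one, via selenoxide 18 (not isolated)
Conditions: H2O2 (30 % aq.), pyridine, CH2Cl2, 0 → 23 °C
Reagents that add atoms: none
Why: Oxidation to the selenoxide and syn-elimination, possible only toward the C27 hydrogens, gives the endocyclic butenolide with C6 unchanged, pyridine suppressing peracid-type side reactions at the terminal olefin.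

Step 13
Reactants: 20 1,3-dithiane; 21 3-chloro-2-methylprop-1-ene
Product: 23 2-(2-methylallyl)-1,3-dithiane, via 2-lithio-1,3-dithiane 22 (not isolated)
Conditions: n-BuLi, THF, −30 °C; then 21, −78 → 0 °C
Reagents that add atoms: none
Why: Corey–Seebach alkylation, in which the sulfur-stabilised 2-lithio-1,3-dithiane displaces chloride from the allylic halide by SN2.

Step 14
Reactants: 19 (5R)-5-{(2S)-2-(2-allyl-1,3-dioxolan-2-yl)-3-[(tert-butyldimethylsilyl)oxy]propyl}furan-2(5H)-one; 23 2-(2-methylallyl)-1,3-dithiane; 24 N,N-dimethylmethyleneiminium iodide (Eschenmoser's salt)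
Product: 27 (4S,5R)-5-{(2S)-2-(2-allyl-1,3-dioxolan-2-yl)-3-[(tert-butyldimethylsilyl)oxy]propyl}-3-[(dimethylamino)methyl]-4-[2-(2-methylallyl)-1,3-dithian-2-yl]oxolan-2-one (C2 as a mixture), via lithiated dithiane 25 (not isolated), via lactone enolate 26 (not isolated)
Conditions: 23, n-BuLi, THF, −30 °C; HMPA, −78 °C; then 19, −78 °C; then 24, −78 → 0 °C
Reagents that add atoms: none
Why: n-BuLi removes the C2–H of dithiane 23 to give the sulfur-stabilised carbanion 25, which in THF/HMPA adds as a solvent-separated ion pair in Michael fashion to C27 of butenolide 19; the resulting lithium enolate 26 is then alkylated on carbon at C2 by the iminium ion (Mannich reaction), so C19–C27 and C2–C1 form in one flask. The closest known reaction type is the tandem conjugate addition of lithiated dithianes to 5-substituted butenolides with electrophilic trapping of the lactone enolate, as used for trans-2,3-disubstituted lignan lactones. No ring is closed. The new stereocentre C27 is controlled by C6: the C7 side chain shields its own face of the planar butenolide, so the bulky nucleophile should enter anti and place C19 trans to C7, while C2 should form mainly trans to C27 but is irrelevant because it becomes sp2 in step 20. The step needs 1,4- over 1,2-addition and no deprotonation at C6, which the soft HMPA-separated dithiane anion and the low temperature should secure, and C- over O-attack on the enolate, which is normal for an iminium electrophile.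

Step 15
Reactants: 27 dithiane Mannich base
Product: 28 (4S,5R)-5-{(2S)-2-(2-allyl-1,3-dioxolan-2-yl)-3-[(tert-butyldimethylsilyl)oxy]propyl}-3-[(dimethylamino)methyl]-4-(3-methylbut-3-enoyl)oxolan-2-one
Conditions: HgCl2, CaCO3, MeCN/H2O, 23 °C
Reagents that add atoms: water, O
Why: Thiophilic divalent mercury hydrolyses the dithioketal to the C19 ketone while HgCl2, a poor oxymercuration reagent, should spare both olefins, and CaCO3 buffering protects the dioxolane, the silyl ether and the β-amino lactone.

Step 16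
Reactants: 28 C19 ketone
Product: 29 (4R,5R)-5-{(2S)-2-(2-allyl-1,3-dioxolan-2-yl)-3-[(tert-butyldimethylsilyl)oxy]propyl}-3-[(dimethylamino)methyl]-4-[(1R)-1-hydroxy-3-methylbut-3-en-1-yl]oxolan-2-one (descriptor change at C27 only)
Conditions: Li(s-Bu)3BH, THF, −78 °C; AcOH, −78 °C
Reagents that add atoms: none
Why: The bulky non-chelating hydride should add through a Felkin–Anh transition state with the C27–C6 bond anti to the incoming hydride, an arrangement that points to the (19R) carbinol, and the cold AcOH quench protonates the alkoxide before it can translactonise onto C3.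

Step 17
Reactants: 29 (19R)-alcohol; 30 (2R)-2-methylbutanoic acid
Product: 31 (1R)-1-{(2R,3S)-2-{(2S)-2-(2-allyl-1,3-dioxolan-2-yl)-3-[(tert-butyldimethylsilyl)oxy]propyl}-4-[(dimethylamino)methyl]-5-oxooxolan-3-yl}-3-methylbut-3-en-1-yl (2R)-2-methylbutanoate
Conditions: EDC·HCl, DMAP, CH2Cl2, 0 → 23 °C
Reagents that add atoms: none
Why: Carbodiimide/DMAP (Steglich) esterification acylates the hindered secondary alcohol under mild conditions that should not epimerise the α-centre of the acid, the tertiary amine being inert.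

Step 18
Reactants: 31 diene ester
Product: 33 ring-A-closed amine: (6R,8S,19R,27S)-configured (Z)-C14=C16 cyclodecene trans-fused to ring B, with C11 dioxolane, C9 OTBS, C2 CH2NMe2 and the C19 (2R)-2-methylbutanoate, via ammonium tosylate 32 (not isolated)
Conditions: TsOH (1.0 equiv), CH2Cl2; second-generation Grubbs catalyst RuCl2(=CHPh)(PCy3)(H2IMes) (10 mol %), CH2Cl2 (1 mM), 40 °C; aq. NaHCO3
Reagents that add atoms: none
Why: Ring-closing metathesis between the monosubstituted C14 olefin (initiation site) and the 1,1-disubstituted C16 olefin should close ring A with loss of ethene, the ten-membered ring enforcing the Z geometry, the trans-fused lactone and the dioxolane quaternary centre pre-organising the chain, and the protonated amine neither binding ruthenium nor offering a competing olefin.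

Step 19
Reactants: 33 ring-A-closed amine
Product: 34 (6R,8S,19R,27S)-configured (Z)-cyclodecenone with free C9 hydroxyl, C11 ketone, C2 CH2NMe2 and the C19 (2R)-2-methylbutanoate
Conditions: 2 M aq. HCl/THF, 23 °C; NaHCO3
Reagents that add atoms: water, O
Why: Aqueous acid hydrolyses the dioxolane and the primary TBS ether in one operation while the amine is protected as its ammonium salt, and dilute acid at ambient temperature should leave C8 and the position of the ring olefin unchanged.

Step 20
Reactants: 34 hydroxy ketone Mannich base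
Product: 37 CNP0219035.1 (6R,8S,14R,16S,19R,27S; ester 2R), via amine N-oxide 35 (not isolated), via epoxy N-oxide 36 (not isolated)
Conditions: m-CPBA (3 equiv), CH2Cl2, 0 → 23 °C
Reagents that add atoms: m-chloroperoxybenzoic acid, O=C(OO)c1cccc(Cl)c1
Why: The peracid first oxidises the tertiary amine to its N-oxide, whose Cope (syn) elimination through the acidic C2–H unveils the exocyclic C1=C2 methylene, and it also epoxidises the electron-rich trisubstituted Z-olefin stereospecifically to the cis-epoxide, expected from the exposed outer face of ring A to give the (14R,16S) isomer, while the electron-poor methylene lactone and the ketone are left alone.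

Compound list
1 | (2R)-2-(but-3-en-1-yl)oxirane | C=CCC[C@@H]1CO1 | starting material
2 | (4R)-4-hydroxyoct-7-enoic acid | OC(=O)CC[C@H](O)CCC=C | intermediate (not isolated)
3 | (5R)-5-(but-3-en-1-yl)oxolan-2-one | O=C1CC[C@@H](CCC=C)O1 | intermediate
4 | 3-[(2R)-5-oxooxolan-2-yl]propanoic acid | O=C1CC[C@@H](CCC(=O)O)O1 | intermediate
5 | (4R)-4-benzyl-1,3-oxazolidin-2-one | O=C1OC[C@@H](Cc2ccccc2)N1 | starting material
6 | mixed anhydride of 4 with pivalic acid | O=C1CC[C@@H](CCC(=O)OC(=O)C(C)(C)C)O1 | intermediate (not isolated)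
7 | (4R)-4-benzyl-3-{3-[(2R)-5-oxooxolan-2-yl]propanoyl}-1,3-oxazolidin-2-one | O=C1CC[C@@H](CCC(=O)N2[C@H](Cc3ccccc3)COC2=O)O1 | intermediate
8 | (Z)-trichlorotitanium enolate of 7 | O=C1CC[C@@H](C/C=C(\O[Ti](Cl)(Cl)Cl)N2[C@H](Cc3ccccc3)COC2=O)O1 | intermediate (not isolated)
9 | (4R)-4-benzyl-3-{(2S)-2-(hydroxymethyl)-3-[(2S)-5-oxooxolan-2-yl]propanoyl}-1,3-oxazolidin-2-one | O=C1CC[C@@H](C[C@@H](CO)C(=O)N2[C@H](Cc3ccccc3)COC2=O)O1 | intermediate
10 | TBS ether of 9 | O=C1CC[C@@H](C[C@@H](CO[Si](C)(C)C(C)(C)C)C(=O)N2[C@H](Cc3ccccc3)COC2=O)O1 | intermediate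
11 | S-ethyl (2S)-2-{[(tert-butyldimethylsilyl)oxy]methyl}-3-[(2S)-5-oxooxolan-2-yl]propanethioate | O=C1CC[C@@H](C[C@@H](CO[Si](C)(C)C(C)(C)C)C(=O)SCC)O1 | intermediate
12 | (2S)-2-{[(tert-butyldimethylsilyl)oxy]methyl}-3-[(2S)-5-oxooxolan-2-yl]propanal | O=C1CC[C@@H](C[C@@H](CO[Si](C)(C)C(C)(C)C)C=O)O1 | intermediate
13 | (5S)-5-[(2S)-2-{[(tert-butyldimethylsilyl)oxy]methyl}-3-hydroxyhex-5-en-1-yl]oxolan-2-one (C11 mixture) | O=C1CC[C@@H](C[C@@H](CO[Si](C)(C)C(C)(C)C)C(O)CC=C)O1 | intermediate
14 | (5S)-5-[(2S)-2-{[(tert-butyldimethylsilyl)oxy]methyl}-3-oxohex-5-en-1-yl]oxolan-2-one | O=C1CC[C@@H](C[C@@H](CO[Si](C)(C)C(C)(C)C)C(=O)CC=C)O1 | intermediate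
15 | (5S)-5-{(2S)-2-(2-allyl-1,3-dioxolan-2-yl)-3-[(tert-butyldimethylsilyl)oxy]propyl}oxolan-2-one | O=C1CC[C@@H](C[C@@H](CO[Si](C)(C)C(C)(C)C)C2(CC=C)OCCO2)O1 | intermediate
16 | lithium enolate of 15 | [Li]OC1=CC[C@@H](C[C@@H](CO[Si](C)(C)C(C)(C)C)C2(CC=C)OCCO2)O1 | intermediate (not isolated)
17 | 3-(phenylselanyl) derivative of 15 (C2 mixture) | O=C1C([Se]c2ccccc2)C[C@@H](C[C@@H](CO[Si](C)(C)C(C)(C)C)C2(CC=C)OCCO2)O1 | intermediate
18 | selenoxide of 17 | O=C1C([Se](=O)c2ccccc2)C[C@@H](C[C@@H](CO[Si](C)(C)C(C)(C)C)C2(CC=C)OCCO2)O1 | intermediate (not isolated)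
19 | (5R)-5-{(2S)-2-(2-allyl-1,3-dioxolan-2-yl)-3-[(tert-butyldimethylsilyl)oxy]propyl}furan-2(5H)-one (key-step precursor) | O=C1C=C[C@@H](C[C@@H](CO[Si](C)(C)C(C)(C)C)C2(CC=C)OCCO2)O1 | intermediate
20 | 1,3-dithiane | C1CSCSC1 | starting material
21 | 3-chloro-2-methylprop-1-ene | C=C(C)CCl | starting material
22 | 2-lithio-1,3-dithiane | [Li]C1SCCCS1 | intermediate (not isolated)
23 | 2-(2-methylallyl)-1,3-dithiane | C=C(C)CC1SCCCS1 | intermediate
24 | N,N-dimethylmethyleneiminium iodide (Eschenmoser's salt) | C=[N+](C)C.[I-] | starting material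
25 | 2-lithio-2-(2-methylallyl)-1,3-dithiane | [Li]C1(CC(C)=C)SCCCS1 | intermediate (not isolated)
26 | lithium enolate of the 1,4-adduct (C19 trans to C7) | [Li]OC1=C[C@H](C2(CC(C)=C)SCCCS2)[C@@H](C[C@@H](CO[Si](C)(C)C(C)(C)C)C2(CC=C)OCCO2)O1 | intermediate (not isolated)
27 | trans-disubstituted lactone Mannich base (6R,8S,27S; C2 mixture), key-step product | CN(C)CC1C(=O)O[C@H](C[C@@H](CO[Si](C)(C)C(C)(C)C)C2(CC=C)OCCO2)[C@H]1C1(CC(C)=C)SCCCS1 | intermediate
28 | C19 ketone (6R,8S,27S) | CN(C)CC1C(=O)O[C@H](C[C@@H](CO[Si](C)(C)C(C)(C)C)C2(CC=C)OCCO2)[C@H]1C(=O)CC(C)=C | intermediate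
29 | (19R)-alcohol | CN(C)CC1C(=O)O[C@H](C[C@@H](CO[Si](C)(C)C(C)(C)C)C2(CC=C)OCCO2)[C@H]1[C@H](O)CC(C)=C | intermediate
30 | (2R)-2-methylbutanoic acid | OC(=O)[C@H](C)CC | starting material
31 | diene ester: (19R) (2R)-2-methylbutanoate of 29 | CN(C)CC1C(=O)O[C@H](C[C@@H](CO[Si](C)(C)C(C)(C)C)C2(CC=C)OCCO2)[C@H]1[C@@H](CC(C)=C)OC(=O)[C@H](C)CC | intermediate
32 | 4-methylbenzenesulfonate salt of 31 | C[NH+](C)CC1C(=O)O[C@H](C[C@@H](CO[Si](C)(C)C(C)(C)C)C2(CC=C)OCCO2)[C@H]1[C@@H](CC(C)=C)OC(=O)[C@H](C)CC.Cc1ccc(cc1)S(=O)(=O)[O-] | intermediate (not isolated)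
33 | ring-A-closed amine, (Z)-C14=C16 (6R,8S,19R,27S), C11 dioxolane, C9 OTBS | CN(C)CC1C(=O)O[C@@H]2C[C@@H](CO[Si](C)(C)C(C)(C)C)C3(OCCO3)C/C=C(C)\C[C@@H](OC(=O)[C@H](C)CC)[C@@H]12 | intermediate
34 | hydroxy ketone Mannich base, (Z)-C14=C16 (6R,8S,19R,27S) | CN(C)CC1C(=O)O[C@@H]2C[C@@H](CO)C(=O)C/C=C(C)\C[C@@H](OC(=O)[C@H](C)CC)[C@@H]12 | intermediate
35 | N-oxide of 34 | C[N+](C)([O-])CC1C(=O)O[C@@H]2C[C@@H](CO)C(=O)C/C=C(C)\C[C@@H](OC(=O)[C@H](C)CC)[C@@H]12 | intermediate (not isolated)
36 | (14R,16S)-epoxide of 35 | C[N+](C)([O-])CC1C(=O)O[C@@H]2C[C@@H](CO)C(=O)C[C@H]3O[C@@]3(C)C[C@@H](OC(=O)[C@H](C)CC)[C@@H]12 | intermediate (not isolated)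
37 | CNP0219035.1 | C=C1C(=O)O[C@@H]2C[C@@H](CO)C(=O)C[C@H]3O[C@@]3(C)C[C@@H](OC(=O)[C@H](C)CC)[C@@H]12 | target

Total step count: 20
Longest linear sequence: 19 steps (steps 1–12, 14–20); step 13 is the one-step side branch to dithiane 23.

Steps most likely to fail

1. Step 18 (ring-closing metathesis). Intermolecular metathesis may outrun closure of the strained ten-membered ring, or turnover may stall at the 1,1-disubstituted olefin. The fallback replaces olefin metathesis by carbonyl olefination. It sets out from 31: the amine is protonated with TsOH and both terminal olefins are cleaved by ozonolysis (O3, CH2Cl2/MeOH, −78 °C; Me2S) to the keto aldehyde F1, which carries the C14 aldehyde and the C16 methyl ketone. Intramolecular McMurry coupling (TiCl3(DME)1.5, Zn–Cu couple, DME, reflux, slow addition) then joins C14 to C16 as the ring olefin, and the route is rejoined at 33.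

2. Step 20 (epoxidation with amine-oxide elimination). Oxygen transfer to the C14=C16 olefin may show poor or inverted facial selectivity, since it rests only on the conformation of ring A. The fallback uses reagent control. It sets out from 34: m-CPBA (1.05 equiv, CH2Cl2, −78 → 23 °C) oxidises only nitrogen, and Cope elimination gives the methylene lactone olefin F2. Shi epoxidation of this olefin (fructose-derived ketone catalyst of the matching enantiomeric series, KHSO5, K2CO3, MeCN/dimethoxymethane/H2O, 0 °C) then delivers the epoxide oxygen under catalyst control and arrives at 37.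

3. Step 16 (ketone reduction). Hydride addition at C19 may show poor facial selectivity, or the C19 alkoxide may translactonise. The fallback makes the esterification stereoconvergent. It sets out from 28: reduction with NaBH4/CeCl3·7H2O (MeOH, −78 °C, AcOH quench) is followed by separation of the epimers. The (19R)-alcohol 29 continues through step 17, while the (19S)-alcohol F3 is esterified with 30 under Mitsunobu conditions (PPh3, DIAD, THF, 0 °C) with inversion at C19, so that both epimers meet at 31.

Further compounds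
F1 | step 18 | keto aldehyde from double ozonolysis of 31 (C14 aldehyde, C16 methyl ketone) | CN(C)CC1C(=O)O[C@H](C[C@@H](CO[Si](C)(C)C(C)(C)C)C2(CC=O)OCCO2)[C@H]1[C@@H](CC(C)=O)OC(=O)[C@H](C)CC
F2 | step 20 | methylene lactone olefin (34 after N-oxidation and Cope elimination) | C=C1C(=O)O[C@@H]2C[C@@H](CO)C(=O)C/C=C(C)\C[C@@H](OC(=O)[C@H](C)CC)[C@@H]12
F3 | step 16 | (19S)-alcohol, C19 epimer of 29 | CN(C)CC1C(=O)O[C@H](C[C@@H](CO[Si](C)(C)C(C)(C)C)C2(CC=C)OCCO2)[C@H]1[C@@H](O)CC(C)=C
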